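**Retrosynthetic overview**
1. The target is a flavanone (O1, C2, C3, C4, C4a–C8a) whose C3 carries C8'' of a luteolin 7''-O-sulfate (flavone locants double-primed). The last step is a one-pot hydrogenolysis of six benzyl ethers and the trichloroethyl sulfate ester of 19.
2. Key disconnection (flavanone ring, closed last): O1–C2 and C4–C4a. The A ring comes from the C,O-dianion of 2-bromo-3,5-bis(benzyloxy)phenol; the C2=C3–C4(=O) unit is held as arylidene lactone 13.
3. Enabling feature: the sulfated O7'' is ortho to C8'', which carries C3. C4 can therefore be tied to O7'' as a five-membered aryl lactone (benzofuran-2(3H)-one fused at C7''/C8''). Its CH2 (future C3) condenses with the B-ring aldehyde (C2), its aryl-ester carbonyl acylates the carbanion, and its opening frees O7'' alone for sulfation. C3 (α to C4=O, benzylic to the flavone) epimerises freely, so E/Z and cis/trans mixtures funnel into the trans isomer.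
4. The lactone comes from an 8-allyl-7-hydroxyflavone (aromatic Claisen, then Lemieux–Johnson cleavage and oxidation). The flavone pyranone comes from Claisen condensation and cyclodehydration of a differentially protected phloroacetophenone.
5. Ring order: flavone pyranone → temporary furanone (lactone) → flavanone pyranone.

Key step: step 11

Assumption: the target is drawn as the free hydrogen sulfate; the final cold cation exchange is taken to deliver this acid form, which is best stored as a salt.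

Step 1
Reactants: 1 2',4',6'-trihydroxyacetophenone
Product: 2 1-[2,6-dihydroxy-4-(methoxymethoxy)phenyl]ethanone
Conditions: MOMCl (1.05 equiv), i-Pr2NEt, CH2Cl2–THF, 0 °C
Reagents that add atoms: chloromethyl methyl ether, COCCl
Why: Williamson-type O-alkylation: the 4-OH, the only phenol not hydrogen-bonded to the acetyl group and the most acidic one, should react first with one equivalent of MOMCl.

Step 2
Reactants: 2 1-[2,6-dihydroxy-4-(methoxymethoxy)phenyl]ethanone
Product: 3 1-[2-(benzyloxy)-6-hydroxy-4-(methoxymethoxy)phenyl]ethanone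
Conditions: BnBr (1.05 equiv), K2CO3, acetone, reflux
Reagents that add atoms: benzyl bromide, BrCc1ccccc1
Why: Williamson etherification of one of the two equivalent chelated ortho-hydroxyls; the remaining OH, now the sole partner of the carbonyl hydrogen bond, reacts much more slowly and stays free.

Step 3
Reactants: 3 1-[2-(benzyloxy)-6-hydroxy-4-(methoxymethoxy)phenyl]ethanone
Product: 4 1-[2-(allyloxy)-6-(benzyloxy)-4-(methoxymethoxy)phenyl]ethanone
Conditions: allyl bromide, K2CO3, DMF, 60 °C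
Reagents that add atoms: allyl bromide, C=CCBr
Why: Williamson O-allylation of the chelated phenol under more forcing carbonate/DMF conditions, tolerated by the MOM and benzyl ethers.

Step 4
Reactants: 4 1-[2-(allyloxy)-6-(benzyloxy)-4-(methoxymethoxy)phenyl]ethanone
Product: 5 1-[3-allyl-6-(benzyloxy)-2-hydroxy-4-(methoxymethoxy)phenyl]ethanone
Conditions: PhNEt2, 190 °C, Ar
Reagents that add atoms: none
Why: Aromatic Claisen rearrangement ([3,3]); the only unsubstituted ortho position is C3, so the allyl group lands between the regenerated (chelated) OH and the OMOM group with no regiochemical ambiguity.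

Step 5
Reactants: 5 1-[3-allyl-6-(benzyloxy)-2-hydroxy-4-(methoxymethoxy)phenyl]ethanone; 6 methyl 3,4-bis(benzyloxy)benzoate
Product: 7 1-[3-allyl-6-(benzyloxy)-2-hydroxy-4-(methoxymethoxy)phenyl]-3-[3,4-bis(benzyloxy)phenyl]propane-1,3-dione
Conditions: NaH (4 equiv), THF, reflux; AcOH quench
Reagents that add atoms: none
Why: Crossed Claisen condensation of the methyl ketone enolate (phenoxide–enolate dianion) with the non-enolisable ester, driven by deprotonation of the 1,3-diketone formed.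

Step 6
Reactants: 7 1-[3-allyl-6-(benzyloxy)-2-hydroxy-4-(methoxymethoxy)phenyl]-3-[3,4-bis(benzyloxy)phenyl]propane-1,3-dione
Product: 8 8-allyl-5-(benzyloxy)-2-[3,4-bis(benzyloxy)phenyl]-7-hydroxy-4H-chromen-4-one
Conditions: conc. HCl (cat.), MeOH–THF, 55 °C
Reagents that add atoms: none
Why: Acid-catalysed cyclodehydration of the o-hydroxyaryl 1,3-diketone through its only free ortho-OH (the other is benzylated) places the allyl group at C8 of the flavone, and the same acid cleaves the MOM acetal so that 7-OH alone is free.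

Step 7
Reactants: 8 8-allyl-5-(benzyloxy)-2-[3,4-bis(benzyloxy)phenyl]-7-hydroxy-4H-chromen-4-one
Product: 10 5-(benzyloxy)-2-[3,4-bis(benzyloxy)phenyl]-8-hydroxy-8,9-dihydro-4H-furo[2,3-h]chromen-4-one (lactol), via arylacetaldehyde 9 (not isolated)
Conditions: OsO4 (2 mol %), NaIO4, 2,6-lutidine, dioxane–H2O, rt
Reagents that add atoms: osmium tetroxide, O=[Os](=O)(=O)=O (catalytic oxygen carrier); sodium periodate, [Na+].[O-][I](=O)(=O)=O (terminal oxidant that supplies the new oxygen)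
Why: Lemieux–Johnson oxidative cleavage of the terminal alkene (the electron-poor flavone C2=C3 bond is not dihydroxylated), the arylacetaldehyde being trapped at once by the neighbouring 7-OH as the five-membered lactol.

Step 8
Reactants: 10 5-(benzyloxy)-2-[3,4-bis(benzyloxy)phenyl]-8-hydroxy-8,9-dihydro-4H-furo[2,3-h]chromen-4-one
Product: 11 5-(benzyloxy)-2-[3,4-bis(benzyloxy)phenyl]-4H-furo[2,3-h]chromene-4,8(9H)-dione (lactone between O7 and the C8 CH2C(=O) unit)
Conditions: TEMPO (10 mol %), PhI(OAc)2, CH2Cl2, rt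
Reagents that add atoms: none
Why: Oxoammonium-mediated (TEMPO/PhI(OAc)2) oxidation of a lactol to the lactone; no free phenol is left to be oxidised.

Step 9
Reactants: 11 5-(benzyloxy)-2-[3,4-bis(benzyloxy)phenyl]-4H-furo[2,3-h]chromene-4,8(9H)-dione; 12 4-(benzyloxy)benzaldehyde
Product: 13 5-(benzyloxy)-9-[4-(benzyloxy)benzylidene]-2-[3,4-bis(benzyloxy)phenyl]-4H-furo[2,3-h]chromene-4,8(9H)-dione (E/Z mixture, E expected to dominate)
Conditions: piperidinium acetate (20 mol %), toluene, reflux (Dean–Stark), Ar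
Reagents that add atoms: none
Why: Knoevenagel condensation at the doubly activated CH2 of the benzofuran-2(3H)-one (α to the lactone carbonyl and benzylic), with an ammonium carboxylate catalyst that spares the lactone; the alkene geometry is of no consequence for the C3 configuration later.

Step 10
Reactants: 14 3,5-bis(benzyloxy)phenol
Product: 15 2-bromo-3,5-bis(benzyloxy)phenol
Conditions: NBS (1.0 equiv), i-Pr2NH (10 mol %), CH2Cl2, –78 → 0 °C
Reagents that add atoms: N-bromosuccinimide, O=C1CCC(=O)N1Br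
Why: Electrophilic aromatic bromination in which the amine–NBS combination delivers bromine ortho to the free hydroxyl by hydrogen bonding (the para isomer, between the two benzyloxy groups, would be separated).

Step 11
Reactants: 13 5-(benzyloxy)-9-[4-(benzyloxy)benzylidene]-2-[3,4-bis(benzyloxy)phenyl]-4H-furo[2,3-h]chromene-4,8(9H)-dione; 15 2-bromo-3,5-bis(benzyloxy)phenol
Product: 19 (2R,3S)-5,7-bis(benzyloxy)-2-[4-(benzyloxy)phenyl]-3-{5-(benzyloxy)-2-[3,4-bis(benzyloxy)phenyl]-4-oxo-7-[(2,2,2-trichloroethoxy)sulfonyloxy]-4H-chromen-8-yl}chroman-4-one, via dilithiated phenoxide 16 (not isolated), via ring-opened chalcone 17 (not isolated), via chalcone trichloroethyl sulfate 18 (not isolated)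
Conditions: 15, n-BuLi (1.0 equiv) then t-BuLi (2.0 equiv), THF, –78 °C; 13, –78 °C; Cl3CCH2OSO2Cl (1.0 equiv), –78 → –40 °C; AcOH (1 equiv); aq. wash, swap to PhCl (no purification); cinchona-derived thiourea (9-amino-9-deoxy-epi-quinine or -epi-quinidine 3,5-bis(trifluoromethyl)phenyl thiourea, 10 mol %, pseudo-enantiomer chosen for the 2R product), rt
Reagents that add atoms: 2,2,2-trichloroethyl chlorosulfate, ClS(=O)(=O)OCC(Cl)(Cl)Cl
Why: Halogen–lithium exchange on the lithium phenoxide of 15 gives the C,O-dianion 16, whose aryl carbon adds 1,2 to the strained aryl-lactone carbonyl of 13 (C4–C4a bond) and expels O7'' as the only non-chelated phenoxide, which the chlorosulfate caps while the O1 phenoxide stays locked in its lithium chelate with the new ketone (17 → 18); after protonation the bifunctional cinchona catalyst delivers O1 to C2 of the enone and the resulting enol is protonated at C3. The closest known reaction types are the acylation of ortho-lithiated phenoxides by esters and lactones, the sulfation of phenoxides with trichloroethyl chlorosulfate and the cinchona-alkaloid-catalysed asymmetric intramolecular oxa-Michael closure of 2'-hydroxychalcones and α-substituted o-acylphenols to chromanones. The one ring that closes (the flavanone pyranone) does so in the 6-endo-trig mode. C2 is set by the catalyst, the alkaloid series being chosen for the 2R sense; C3 is set by thermodynamic, amine-mediated epimerisation that places both aryl groups equatorial (trans, hence 3S once C2 is R), so that the E/Z mixture of 13 and any cis isomer converge on one stereoisomer. The step needs carbonyl over conjugate addition (hard aryllithium at –78 °C, β-carbon deactivated by the p-benzyloxyphenyl group), O7'' over O1 sulfation (chelation of O1), closure through O1 rather than O7'' (the latter would be 5-endo and is capped anyway) and a slow retro-oxa-Michael reaction, which the 6'-benzyloxy and α-aryl groups should secure by destabilising the open chalcone.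

Step 12
Reactants: 19 (2R,3S)-5,7-bis(benzyloxy)-2-[4-(benzyloxy)phenyl]-3-{5-(benzyloxy)-2-[3,4-bis(benzyloxy)phenyl]-4-oxo-7-[(2,2,2-trichloroethoxy)sulfonyloxy]-4H-chromen-8-yl}chroman-4-one
Product: 20 2-(3,4-dihydroxyphenyl)-8-[(2R,3S)-5,7-dihydroxy-2-(4-hydroxyphenyl)-4-oxochroman-3-yl]-5-hydroxy-4-oxo-4H-chromen-7-yl hydrogen sulfate (target)
Conditions: 10% Pd/C, HCO2NH4, MeOH–THF, rt; Dowex 50W (H+), 0 °C
Reagents that add atoms: none
Why: Palladium-catalysed transfer hydrogenolysis cleaves the six aryl benzyl ethers and reductively fragments the trichloroethyl ester to the aryl sulfate under neutral conditions that leave C2 and C3 untouched, and cold cation exchange gives the acid form.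

**Compound list**
1 | 2',4',6'-trihydroxyacetophenone | CC(=O)c1c(O)cc(O)cc1O | starting material
2 | 1-[2,6-dihydroxy-4-(methoxymethoxy)phenyl]ethanone | CC(=O)c1c(O)cc(OCOC)cc1O | intermediate
3 | 1-[2-(benzyloxy)-6-hydroxy-4-(methoxymethoxy)phenyl]ethanone | CC(=O)c1c(O)cc(OCOC)cc1OCc1ccccc1 | intermediate
4 | 1-[2-(allyloxy)-6-(benzyloxy)-4-(methoxymethoxy)phenyl]ethanone | CC(=O)c1c(OCC=C)cc(OCOC)cc1OCc1ccccc1 | intermediate
5 | 1-[3-allyl-6-(benzyloxy)-2-hydroxy-4-(methoxymethoxy)phenyl]ethanone | CC(=O)c1c(O)c(CC=C)c(OCOC)cc1OCc1ccccc1 | intermediate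
6 | methyl 3,4-bis(benzyloxy)benzoate | COC(=O)c1ccc(OCc2ccccc2)c(OCc2ccccc2)c1 | starting material
7 | 1-[3-allyl-6-(benzyloxy)-2-hydroxy-4-(methoxymethoxy)phenyl]-3-[3,4-bis(benzyloxy)phenyl]propane-1,3-dione | C=CCc1c(O)c(C(=O)CC(=O)c2ccc(OCc3ccccc3)c(OCc3ccccc3)c2)c(OCc2ccccc2)cc1OCOC | intermediate
8 | 8-allyl-5-(benzyloxy)-2-[3,4-bis(benzyloxy)phenyl]-7-hydroxy-4H-chromen-4-one | C=CCc1c(O)cc(OCc2ccccc2)c2c(=O)cc(-c3ccc(OCc4ccccc4)c(OCc4ccccc4)c3)oc12 | intermediate
9 | 2-{5-(benzyloxy)-2-[3,4-bis(benzyloxy)phenyl]-7-hydroxy-4-oxo-4H-chromen-8-yl}acetaldehyde | O=CCc1c(O)cc(OCc2ccccc2)c2c(=O)cc(-c3ccc(OCc4ccccc4)c(OCc4ccccc4)c3)oc12 | intermediate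
10 | 5-(benzyloxy)-2-[3,4-bis(benzyloxy)phenyl]-8-hydroxy-8,9-dihydro-4H-furo[2,3-h]chromen-4-one (racemic lactol) | OC1Oc2cc(OCc3ccccc3)c3c(=O)cc(-c4ccc(OCc5ccccc5)c(OCc5ccccc5)c4)oc3c2C1 | intermediate
11 | 5-(benzyloxy)-2-[3,4-bis(benzyloxy)phenyl]-4H-furo[2,3-h]chromene-4,8(9H)-dione | O=C1Oc2cc(OCc3ccccc3)c3c(=O)cc(-c4ccc(OCc5ccccc5)c(OCc5ccccc5)c4)oc3c2C1 | intermediate
12 | 4-(benzyloxy)benzaldehyde | O=Cc1ccc(OCc2ccccc2)cc1 | starting material
13 | 5-(benzyloxy)-9-[4-(benzyloxy)benzylidene]-2-[3,4-bis(benzyloxy)phenyl]-4H-furo[2,3-h]chromene-4,8(9H)-dione (E/Z) | O=C1Oc2cc(OCc3ccccc3)c3c(=O)cc(-c4ccc(OCc5ccccc5)c(OCc5ccccc5)c4)oc3c2C1=Cc1ccc(OCc2ccccc2)cc1 | intermediate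
14 | 3,5-bis(benzyloxy)phenol | Oc1cc(OCc2ccccc2)cc(OCc2ccccc2)c1 | starting material
15 | 2-bromo-3,5-bis(benzyloxy)phenol | Oc1cc(OCc2ccccc2)cc(OCc2ccccc2)c1Br | intermediate
16 | lithium 3,5-bis(benzyloxy)-2-lithiophenoxide | [Li]Oc1cc(OCc2ccccc2)cc(OCc2ccccc2)c1[Li] | intermediate
17 | (E/Z)-1-[2,4-bis(benzyloxy)-6-hydroxyphenyl]-2-{5-(benzyloxy)-2-[3,4-bis(benzyloxy)phenyl]-7-hydroxy-4-oxo-4H-chromen-8-yl}-3-[4-(benzyloxy)phenyl]prop-2-en-1-one (present in the flask as its dilithium bis-phenoxide; drawn neutral) | O=C(c1c(O)cc(OCc2ccccc2)cc1OCc1ccccc1)C(=Cc1ccc(OCc2ccccc2)cc1)c1c(O)cc(OCc2ccccc2)c2c(=O)cc(-c3ccc(OCc4ccccc4)c(OCc4ccccc4)c3)oc12 | intermediate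
18 | (E/Z)-1-[2,4-bis(benzyloxy)-6-hydroxyphenyl]-2-{5-(benzyloxy)-2-[3,4-bis(benzyloxy)phenyl]-4-oxo-7-[(2,2,2-trichloroethoxy)sulfonyloxy]-4H-chromen-8-yl}-3-[4-(benzyloxy)phenyl]prop-2-en-1-one | O=C(c1c(O)cc(OCc2ccccc2)cc1OCc1ccccc1)C(=Cc1ccc(OCc2ccccc2)cc1)c1c(OS(=O)(=O)OCC(Cl)(Cl)Cl)cc(OCc2ccccc2)c2c(=O)cc(-c3ccc(OCc4ccccc4)c(OCc4ccccc4)c3)oc12 | intermediate
19 | (2R,3S)-5,7-bis(benzyloxy)-2-[4-(benzyloxy)phenyl]-3-{5-(benzyloxy)-2-[3,4-bis(benzyloxy)phenyl]-4-oxo-7-[(2,2,2-trichloroethoxy)sulfonyloxy]-4H-chromen-8-yl}chroman-4-one | O=C1c2c(OCc3ccccc3)cc(OCc3ccccc3)cc2O[C@@H](c2ccc(OCc3ccccc3)cc2)[C@@H]1c1c(OS(=O)(=O)OCC(Cl)(Cl)Cl)cc(OCc2ccccc2)c2c(=O)cc(-c3ccc(OCc4ccccc4)c(OCc4ccccc4)c3)oc12 | intermediate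
20 | 2-(3,4-dihydroxyphenyl)-8-[(2R,3S)-5,7-dihydroxy-2-(4-hydroxyphenyl)-4-oxochroman-3-yl]-5-hydroxy-4-oxo-4H-chromen-7-yl hydrogen sulfate | O=C1c2c(O)cc(O)cc2O[C@@H](c2ccc(O)cc2)[C@@H]1c1c(OS(=O)(=O)O)cc(O)c2c(=O)cc(-c3ccc(O)c(O)c3)oc12 | target

**Step count and risks**
Total steps: 12. Longest linear sequence: 11 (steps 1–9, 11, 12).

Step 11 (most likely to fail). What may go wrong: the aryllithium adds in conjugate fashion to the arylidene lactone, the chlorosulfate fails to discriminate between the two phenoxides, or lithium salts carried into the ring closure erode the facial selectivity. Fallback, setting out from 13 and coming back at 19: the lactone 13 is opened with N,O-dimethylhydroxylamine hydrochloride/i-PrMgCl (THF, –20 °C) to the N-methoxy-N-methyl acrylamide F1. Its free 7-OH is silylated (TBSCl, imidazole) to the silyl ether F2. Dianion 16 then adds once to the Weinreb amide to give the isolated and purified 2'-hydroxychalcone F3. The cinchona-catalysed oxa-Michael closure is run on this clean material to the 7''-O-silyl flavanone F4. HF·pyridine frees the 7''-phenol F5, and Cl3CCH2OSO2Cl/Et3N/DMAP gives 19.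

Step 12. What may go wrong: transfer hydrogenation also saturates the flavone C2''=C3'' bond, or the hindered benzyl ethers lag behind so that prolonged exposure erodes the sulfate. Fallback, from 19 to 20: the trichloroethyl group is first removed without palladium (zinc dust, HCO2NH4, MeOH) to give the hexa-O-benzyl hydrogen sulfate F6, handled as its ammonium salt. This is then debenzylated under 1 atm H2 over Pd(OH)2/C in THF–MeOH with close monitoring and converted into 20 by cold cation exchange.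

Step 10. What may go wrong: bromination para to the hydroxyl (between the two benzyloxy groups) competes with the wanted ortho substitution. Fallback, from 14 to 15: 14 is converted into its methoxymethyl ether F7 (MOMCl, i-Pr2NEt). Directed ortho-lithiation at the MOM-flanked position (n-BuLi, THF, –20 °C) and quenching with 1,2-dibromotetrafluoroethane gives the aryl bromide F8. HCl/MeOH then returns 15.

Further compounds
F1 | step 11 | (E/Z)-2-{5-(benzyloxy)-2-[3,4-bis(benzyloxy)phenyl]-7-hydroxy-4-oxo-4H-chromen-8-yl}-3-[4-(benzyloxy)phenyl]-N-methoxy-N-methylprop-2-enamide | CON(C)C(=O)C(=Cc1ccc(OCc2ccccc2)cc1)c1c(O)cc(OCc2ccccc2)c2c(=O)cc(-c3ccc(OCc4ccccc4)c(OCc4ccccc4)c3)oc12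
F2 | step 11 | (E/Z)-2-{5-(benzyloxy)-2-[3,4-bis(benzyloxy)phenyl]-7-[(tert-butyldimethylsilyl)oxy]-4-oxo-4H-chromen-8-yl}-3-[4-(benzyloxy)phenyl]-N-methoxy-N-methylprop-2-enamide | CON(C)C(=O)C(=Cc1ccc(OCc2ccccc2)cc1)c1c(O[Si](C)(C)C(C)(C)C)cc(OCc2ccccc2)c2c(=O)cc(-c3ccc(OCc4ccccc4)c(OCc4ccccc4)c3)oc12
F3 | step 11 | (E/Z)-1-[2,4-bis(benzyloxy)-6-hydroxyphenyl]-2-{5-(benzyloxy)-2-[3,4-bis(benzyloxy)phenyl]-7-[(tert-butyldimethylsilyl)oxy]-4-oxo-4H-chromen-8-yl}-3-[4-(benzyloxy)phenyl]prop-2-en-1-one | O=C(c1c(O)cc(OCc2ccccc2)cc1OCc1ccccc1)C(=Cc1ccc(OCc2ccccc2)cc1)c1c(O[Si](C)(C)C(C)(C)C)cc(OCc2ccccc2)c2c(=O)cc(-c3ccc(OCc4ccccc4)c(OCc4ccccc4)c3)oc12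
F4 | step 11 | (2R,3S)-5,7-bis(benzyloxy)-2-[4-(benzyloxy)phenyl]-3-{5-(benzyloxy)-2-[3,4-bis(benzyloxy)phenyl]-7-[(tert-butyldimethylsilyl)oxy]-4-oxo-4H-chromen-8-yl}chroman-4-one | O=C1c2c(OCc3ccccc3)cc(OCc3ccccc3)cc2O[C@@H](c2ccc(OCc3ccccc3)cc2)[C@@H]1c1c(O[Si](C)(C)C(C)(C)C)cc(OCc2ccccc2)c2c(=O)cc(-c3ccc(OCc4ccccc4)c(OCc4ccccc4)c3)oc12
F5 | step 11 | (2R,3S)-5,7-bis(benzyloxy)-2-[4-(benzyloxy)phenyl]-3-{5-(benzyloxy)-2-[3,4-bis(benzyloxy)phenyl]-7-hydroxy-4-oxo-4H-chromen-8-yl}chroman-4-one | O=C1c2c(OCc3ccccc3)cc(OCc3ccccc3)cc2O[C@@H](c2ccc(OCc3ccccc3)cc2)[C@@H]1c1c(O)cc(OCc2ccccc2)c2c(=O)cc(-c3ccc(OCc4ccccc4)c(OCc4ccccc4)c3)oc12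
F6 | step 12 | 5-(benzyloxy)-2-[3,4-bis(benzyloxy)phenyl]-8-{(2R,3S)-5,7-bis(benzyloxy)-2-[4-(benzyloxy)phenyl]-4-oxochroman-3-yl}-4-oxo-4H-chromen-7-yl hydrogen sulfate | O=C1c2c(OCc3ccccc3)cc(OCc3ccccc3)cc2O[C@@H](c2ccc(OCc3ccccc3)cc2)[C@@H]1c1c(OS(=O)(=O)O)cc(OCc2ccccc2)c2c(=O)cc(-c3ccc(OCc4ccccc4)c(OCc4ccccc4)c3)oc12
F7 | step 10 | 1,3-bis(benzyloxy)-5-(methoxymethoxy)benzene | COCOc1cc(OCc2ccccc2)cc(OCc2ccccc2)c1
F8 | step 10 | 1,5-bis(benzyloxy)-2-bromo-3-(methoxymethoxy)benzene | COCOc1cc(OCc2ccccc2)cc(OCc2ccccc2)c1Br
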